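**Retrosynthetic overview**

- Feature: in the pyranone ring the bridge CH2 sits on C3, between the C2 lactone carbonyl and the C4 enol carbon. C2–C3–C4 with the bridge is therefore an arylmethylmalonyl unit, and O1, C6 (ethyl) and C5 (methyl) are the enol of 3-pentanone.
- Key disconnection: C4–C5 and O1–C2 of the pyranone, giving arylmethylmalonic acid 17 (used as its dichloride) and enol silane 19. The two phenols are allyl ethers during the annulation and are freed afterwards.
- Diacid 17 comes from aldehyde 13 by reductive Knoevenagel condensation with Meldrum's acid and hydrolysis of the acylal.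
- The hexasubstituted benzene ring is that of 5-methoxyresorcinol. Two directed ortho-metalations of its bis-MOM ether place the prenyl group (between the acetals) and the (R)-2-methylbutanoyl group (Weinreb amide, stereocenter bought). After MOM removal, ortho-formylation fills the last ring carbon and both phenols are allylated.
- Ring order: the benzene ring is bought; the pyranone ring is the only ring formed, in step 11.

Key step: step 11

Remark: enol silane 19 is drawn as its Z isomer; any E isomer formed with it gives the same pyranone, because the geometry of that double bond is lost on ring closure.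

**Route**

Step 1
Reactants: 1 5-methoxyresorcinol
Product: 2 1-methoxy-3,5-bis(methoxymethoxy)benzene
Conditions: MOMCl, i-Pr2NEt, CH2Cl2, 0 °C → rt
Reagents that add atoms: chloromethyl methyl ether (MOMCl), COCCl
Why: O-alkylation of both phenols with the reactive alpha-chloro ether under amine base (MOM ether formation) should be clean, and the two acetals are the directing groups needed in steps 2 and 4.

Step 2
Reactants: 2 1-methoxy-3,5-bis(methoxymethoxy)benzene
Product: 4 5-methoxy-1,3-bis(methoxymethoxy)-2-(3-methylbut-2-enyl)benzene, via aryllithium 3 (not isolated)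
Conditions: n-BuLi, THF, 0 °C; CuBr·SMe2 (10 mol%), prenyl bromide, −78 °C → rt
Reagents that add atoms: prenyl bromide (1-bromo-3-methylbut-2-ene), CC(C)=CCBr
Why: directed ortho-metalation should take place at the ring carbon flanked by the two chelating MOM acetals, which direct more strongly than the anisole oxygen, and copper-catalysed SN2 allylation at the primary carbon of prenyl bromide gives the linear prenyl group on a still symmetrical arene.

Step 3
Reactants: 5 (R)-2-methylbutanoic acid
Product: 7 (2R)-N-methoxy-N,2-dimethylbutanamide, via acyl imidazole 6 (not isolated)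
Conditions: CDI, CH2Cl2, 0 °C → rt; then MeNHOMe·HCl, rt
Reagents that add atoms: N,O-dimethylhydroxylamine hydrochloride, CNOC.Cl
Why: Weinreb amide formation through the acyl imidazolide (CDI activation) uses no base strong enough to enolise the acyl group, so the R stereocenter of 5 is carried over unchanged.

Step 4
Reactants: 4 5-methoxy-1,3-bis(methoxymethoxy)-2-(3-methylbut-2-enyl)benzene; 7 (2R)-N-methoxy-N,2-dimethylbutanamide
Product: 10 (2R)-1-[6-methoxy-2,4-bis(methoxymethoxy)-3-(3-methylbut-2-enyl)phenyl]-2-methylbutan-1-one, via aryllithium 8 (not isolated), via tetrahedral lithium adduct 9 (not isolated)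
Conditions: n-BuLi, THF, 0 °C; then 7, −78 → 0 °C; saturated aqueous NH4Cl
Reagents that add atoms: none
Why: the second directed ortho-metalation can only occur at the two equivalent ring carbons between a MOM acetal and the methoxy group, and the Weinreb ketone synthesis stops at chelated adduct 9 until the quench, so one regioisomer should form without over-addition and with the R stereocenter of 7 intact.

Step 5
Reactants: 10 (2R)-1-[6-methoxy-2,4-bis(methoxymethoxy)-3-(3-methylbut-2-enyl)phenyl]-2-methylbutan-1-one
Product: 11 (2R)-1-[2,4-dihydroxy-6-methoxy-3-(3-methylbut-2-enyl)phenyl]-2-methylbutan-1-one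
Conditions: concentrated aqueous HCl, MeOH, rt
Reagents that add atoms: none
Why: acid-catalysed transacetalisation with methanol (MOM cleavage) removes both acetals at room temperature, the one chelated to the ketone first, and is expected to outpace addition of the flanking phenols to the prenyl alkene.

Step 6
Reactants: 11 (2R)-1-[2,4-dihydroxy-6-methoxy-3-(3-methylbut-2-enyl)phenyl]-2-methylbutan-1-one
Product: 12 2,4-dihydroxy-6-methoxy-5-[(2R)-2-methylbutanoyl]-3-(3-methylbut-2-enyl)benzaldehyde
Conditions: MgCl2, Et3N, (CH2O)n, MeCN, 70 °C; aqueous citric acid work-up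
Reagents that add atoms: paraformaldehyde (formaldehyde), C=O
Why: in this Casnati–Skattebøl ortho-formylation the magnesium phenoxide of the C4 hydroxyl delivers formaldehyde to the only unsubstituted ring carbon and a second formaldehyde oxidises the benzylic alkoxide by hydride transfer, all without acid, so the ortho-prenyl phenol cannot close to a chroman.

Step 7
Reactants: 12 2,4-dihydroxy-6-methoxy-5-[(2R)-2-methylbutanoyl]-3-(3-methylbut-2-enyl)benzaldehyde
Product: 13 2,4-bis(allyloxy)-6-methoxy-5-[(2R)-2-methylbutanoyl]-3-(3-methylbut-2-enyl)benzaldehyde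
Conditions: allyl bromide, K2CO3, DMF, 50 °C
Reagents that add atoms: allyl bromide, C=CCBr
Why: Williamson O-allylation in DMF alkylates both hydrogen-bonded phenols, and K2CO3 is too weak a base to enolise the hindered ketone, so the stereocenter is safe.

Step 8
Reactants: 13 2,4-bis(allyloxy)-6-methoxy-5-[(2R)-2-methylbutanoyl]-3-(3-methylbut-2-enyl)benzaldehyde; 14 2,2-dimethyl-1,3-dioxane-4,6-dione (Meldrum's acid)
Product: 16 5-{[2,4-bis(allyloxy)-6-methoxy-5-[(2R)-2-methylbutanoyl]-3-(3-methylbut-2-enyl)phenyl]methyl}-2,2-dimethyl-1,3-dioxane-4,6-dione, via arylidene dioxanedione 15 (not isolated)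
Conditions: Hantzsch ester, L-proline (20 mol%), EtOH, rt
Reagents that add atoms: none
Why: in this organocatalytic reductive Knoevenagel alkylation, proline-catalysed condensation of the acidic dioxanedione with the aldehyde gives electrophilic arylidene 15, which the Hantzsch ester reduces by conjugate hydride transfer while the hindered ketone and the three alkenes stay inert.

Step 9
Reactants: 16 5-{[2,4-bis(allyloxy)-6-methoxy-5-[(2R)-2-methylbutanoyl]-3-(3-methylbut-2-enyl)phenyl]methyl}-2,2-dimethyl-1,3-dioxane-4,6-dione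
Product: 17 2-{[2,4-bis(allyloxy)-6-methoxy-5-[(2R)-2-methylbutanoyl]-3-(3-methylbut-2-enyl)phenyl]methyl}propanedioic acid
Conditions: THF/H2O, NaOAc/AcOH buffer (pH 4.5), 60 °C; then pH 2 at 0 °C and extraction
Reagents that add atoms: water, O
Why: hydrolysis of the activated acylal opens the neutral dioxanedione ring with loss of acetone to give the malonic acid, and the acetate buffer and moderate temperature guard the prenyl alkene against acid-catalysed hydration and the diacid against decarboxylation.

Step 10
Reactants: 18 3-pentanone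
Product: 19 (Z)-3-(trimethylsilyloxy)pent-2-ene
Conditions: TMSOTf, Et3N, CH2Cl2, 0 °C
Reagents that add atoms: trimethylsilyl trifluoromethanesulfonate, C[Si](C)(C)OS(=O)(=O)C(F)(F)F
Why: soft enolisation and O-silylation of a symmetrical ketone can give only one constitutional enol silane.

Step 11
Reactants: 17 2-{[2,4-bis(allyloxy)-6-methoxy-5-[(2R)-2-methylbutanoyl]-3-(3-methylbut-2-enyl)phenyl]methyl}propanedioic acid; 19 (Z)-3-(trimethylsilyloxy)pent-2-ene
Product: 22 3-{[2,4-bis(allyloxy)-6-methoxy-5-[(2R)-2-methylbutanoyl]-3-(3-methylbut-2-enyl)phenyl]methyl}-6-ethyl-4-hydroxy-5-methyl-2H-pyran-2-one, via malonyl dichloride 20 (not isolated), via diketo acid chloride 21 (not isolated)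
Conditions: 1-chloro-N,N,2-trimethylprop-1-en-1-amine (2.1 equiv), CH2Cl2, 0 °C → rt; then 19 (1.5 equiv), −78 °C → rt; pH 7 phosphate buffer
Reagents that add atoms: none
Why: The chloroenamine turns both carboxyl groups of 17 into acyl chlorides without acid or base (20), the nucleophilic carbon of 19 is acylated by one of them (or by the (chlorocarbonyl)ketene that 20 forms by loss of HCl) with loss of Me3SiCl to give 21, and the enol oxygen of the ethyl ketone of 21 then displaces chloride from the second acyl chloride before the dione tautomerises to the 4-hydroxy-2-pyranone. The closest known reaction type is the condensation of monosubstituted malonyl dichlorides or (chlorocarbonyl)ketenes with ketones and enol silanes to 3-substituted 4-hydroxy-2-pyranones. The pyranone ring is closed by the intermolecular C4–C5 acylation followed by a 6-exo-trig lactonisation that forms O1–C2. No stereocenter is formed, since C3 and C5 end as sp2 carbons, and the R center beside the aryl ketone is not at risk because no base is present and the HCl set free is buffered by the amide by-product at low temperature. The step needs chemoselectivity: the allyl ethers keep the ring oxygen ortho to the bridge from lactonising to a dihydrocoumarin, the fully substituted arene cannot undergo Friedel–Crafts acylation, the symmetrical ketone offers only one alpha carbon, and the substituent on C3 blocks a second acylation of the product.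

Step 12
Reactants: 22 3-{[2,4-bis(allyloxy)-6-methoxy-5-[(2R)-2-methylbutanoyl]-3-(3-methylbut-2-enyl)phenyl]methyl}-6-ethyl-4-hydroxy-5-methyl-2H-pyran-2-one
Product: 23 3-{[2,4-dihydroxy-6-methoxy-5-[(2R)-2-methylbutanoyl]-3-(3-methylbut-2-enyl)phenyl]methyl}-6-ethyl-4-hydroxy-5-methyl-2H-pyran-2-one
Conditions: Pd(PPh3)4 (5 mol%), morpholine, THF, rt; pH 5 phosphate wash
Reagents that add atoms: none
Why: in this Tsuji–Trost deallylation zerovalent palladium ionises the two aryl allyl ethers to allylpalladium phenoxides and morpholine captures the allyl groups irreversibly, while the prenyl group (no leaving group), the pyranone and the stereocenter are not touched under these nearly neutral conditions.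

**Compound list**

1 | 5-methoxyresorcinol (5-methoxybenzene-1,3-diol) | COc1cc(O)cc(O)c1 | starting material
2 | 1-methoxy-3,5-bis(methoxymethoxy)benzene | COCOc1cc(OC)cc(OCOC)c1 | intermediate
3 | [4-methoxy-2,6-bis(methoxymethoxy)phenyl]lithium | [Li]c1c(OCOC)cc(OC)cc1OCOC | intermediate (not isolated)
4 | 5-methoxy-1,3-bis(methoxymethoxy)-2-(3-methylbut-2-enyl)benzene | COCOc1cc(OC)cc(OCOC)c1CC=C(C)C | intermediate
5 | (R)-2-methylbutanoic acid | OC(=O)[C@H](C)CC | starting material
6 | (2R)-1-(imidazol-1-yl)-2-methylbutan-1-one | O=C([C@H](C)CC)n1ccnc1 | intermediate (not isolated)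
7 | (2R)-N-methoxy-N,2-dimethylbutanamide | CON(C)C(=O)[C@H](C)CC | intermediate
8 | [6-methoxy-2,4-bis(methoxymethoxy)-3-(3-methylbut-2-enyl)phenyl]lithium | [Li]c1c(OCOC)c(CC=C(C)C)c(OCOC)cc1OC | intermediate (not isolated)
9 | lithium (2R)-1-[methoxy(methyl)amino]-1-[6-methoxy-2,4-bis(methoxymethoxy)-3-(3-methylbut-2-enyl)phenyl]-2-methylbutan-1-olate (tetrahedral adduct, carbinol carbon unassigned) | [Li]OC(N(C)OC)([C@H](C)CC)c1c(OCOC)c(CC=C(C)C)c(OCOC)cc1OC | intermediate (not isolated)
10 | (2R)-1-[6-methoxy-2,4-bis(methoxymethoxy)-3-(3-methylbut-2-enyl)phenyl]-2-methylbutan-1-one | COc1cc(OCOC)c(CC=C(C)C)c(OCOC)c1C(=O)[C@H](C)CC | intermediate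
11 | (2R)-1-[2,4-dihydroxy-6-methoxy-3-(3-methylbut-2-enyl)phenyl]-2-methylbutan-1-one | COc1cc(O)c(CC=C(C)C)c(O)c1C(=O)[C@H](C)CC | intermediate
12 | 2,4-dihydroxy-6-methoxy-5-[(2R)-2-methylbutanoyl]-3-(3-methylbut-2-enyl)benzaldehyde | O=Cc1c(O)c(CC=C(C)C)c(O)c(C(=O)[C@H](C)CC)c1OC | intermediate
13 | 2,4-bis(allyloxy)-6-methoxy-5-[(2R)-2-methylbutanoyl]-3-(3-methylbut-2-enyl)benzaldehyde | O=Cc1c(OCC=C)c(CC=C(C)C)c(OCC=C)c(C(=O)[C@H](C)CC)c1OC | intermediate
14 | 2,2-dimethyl-1,3-dioxane-4,6-dione (Meldrum's acid) | CC1(C)OC(=O)CC(=O)O1 | starting material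
15 | 5-{[2,4-bis(allyloxy)-6-methoxy-5-[(2R)-2-methylbutanoyl]-3-(3-methylbut-2-enyl)phenyl]methylidene}-2,2-dimethyl-1,3-dioxane-4,6-dione | CC1(C)OC(=O)C(=Cc2c(OCC=C)c(CC=C(C)C)c(OCC=C)c(C(=O)[C@H](C)CC)c2OC)C(=O)O1 | intermediate (not isolated)
16 | 5-{[2,4-bis(allyloxy)-6-methoxy-5-[(2R)-2-methylbutanoyl]-3-(3-methylbut-2-enyl)phenyl]methyl}-2,2-dimethyl-1,3-dioxane-4,6-dione | CC1(C)OC(=O)C(Cc2c(OCC=C)c(CC=C(C)C)c(OCC=C)c(C(=O)[C@H](C)CC)c2OC)C(=O)O1 | intermediate
17 | 2-{[2,4-bis(allyloxy)-6-methoxy-5-[(2R)-2-methylbutanoyl]-3-(3-methylbut-2-enyl)phenyl]methyl}propanedioic acid | OC(=O)C(Cc1c(OCC=C)c(CC=C(C)C)c(OCC=C)c(C(=O)[C@H](C)CC)c1OC)C(=O)O | intermediate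
18 | 3-pentanone | CCC(=O)CC | starting material
19 | (Z)-3-(trimethylsilyloxy)pent-2-ene | C/C=C(/CC)O[Si](C)(C)C | intermediate
20 | 2-{[2,4-bis(allyloxy)-6-methoxy-5-[(2R)-2-methylbutanoyl]-3-(3-methylbut-2-enyl)phenyl]methyl}propanedioyl dichloride | ClC(=O)C(Cc1c(OCC=C)c(CC=C(C)C)c(OCC=C)c(C(=O)[C@H](C)CC)c1OC)C(=O)Cl | intermediate (not isolated)
21 | 2-{[2,4-bis(allyloxy)-6-methoxy-5-[(2R)-2-methylbutanoyl]-3-(3-methylbut-2-enyl)phenyl]methyl}-4-methyl-3,5-dioxoheptanoyl chloride (chain carbons 2 and 4 unassigned) | CCC(=O)C(C)C(=O)C(Cc1c(OCC=C)c(CC=C(C)C)c(OCC=C)c(C(=O)[C@H](C)CC)c1OC)C(=O)Cl | intermediate (not isolated)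
22 | 3-{[2,4-bis(allyloxy)-6-methoxy-5-[(2R)-2-methylbutanoyl]-3-(3-methylbut-2-enyl)phenyl]methyl}-6-ethyl-4-hydroxy-5-methyl-2H-pyran-2-one | CCc1oc(=O)c(Cc2c(OCC=C)c(CC=C(C)C)c(OCC=C)c(C(=O)[C@H](C)CC)c2OC)c(O)c1C | intermediate
23 | 3-{[2,4-dihydroxy-6-methoxy-5-[(2R)-2-methylbutanoyl]-3-(3-methylbut-2-enyl)phenyl]methyl}-6-ethyl-4-hydroxy-5-methyl-2H-pyran-2-one | CCc1oc(=O)c(Cc2c(O)c(CC=C(C)C)c(O)c(C(=O)[C@H](C)CC)c2OC)c(O)c1C | target

**Step count and risks**

Total step count: 12. Longest linear sequence: 10 steps (steps 1, 2, 4, 5, 6, 7, 8, 9, 11, 12, from 5-methoxyresorcinol).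

The three steps most likely to fail:

1. Step 11 (annulation). The acyl chloride may be captured by the neighbouring ether oxygen with loss of allyl chloride (dealkylative lactonisation). The enol silane may also be acylated on oxygen instead of carbon, or the ketene may oligomerise before it is trapped. Fallback: the pyranone is made first and joined to the arene by a known reductive alkylation. Enol silane 19 and malonyl dichloride (ClC(=O)CC(=O)Cl; Et2O, −78 °C → rt) should give 6-ethyl-4-hydroxy-5-methyl-2H-pyran-2-one F1. Aldehyde 13, F1, Hantzsch ester and L-proline (CH2Cl2, rt) should then condense to the 3-arylmethylidene pyran-2,4-dione F2, which is reduced in the flask to 22, where the route is rejoined.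

2. Step 6 (formylation). The chelated, acyl-substituted phenoxide may be too weak a nucleophile at the crowded last ring carbon. Prolonged heating of the magnesium chelate with Et3N may also enolise the ketone and erode the stereocenter. Fallback: the formyl group is introduced by metalation before the ketone. Aryllithium 8, made from 4 as in step 4, is quenched with DMF to give 6-methoxy-2,4-bis(methoxymethoxy)-3-(3-methylbut-2-enyl)benzaldehyde F3. Condensation with N,N'-dimethylethane-1,2-diamine (toluene, molecular sieves) masks the aldehyde as 2-aryl-1,3-dimethylimidazolidine F4. n-BuLi (THF, 0 °C) then metalates the last ring carbon to aryllithium F5, which adds to Weinreb amide 7 and gives, after NH4Cl quench, keto aminal F6. Aqueous HCl in MeOH removes the aminal and both MOM groups and returns the route at 12.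

3. Step 9 (acylal hydrolysis). Hydrolysis may be too slow at the buffered pH, and longer heating may bring decarboxylation of the malonic acid or hydration of the prenyl alkene. Fallback: the ring is opened by an alcohol instead of water. Heating 16 with 2-(trimethylsilyl)ethanol (toluene, 90 °C) should give, with loss of acetone, the malonic acid mono[2-(trimethylsilyl)ethyl] ester F7. Bu4NF (THF, rt) followed by cold acidification to pH 2 should cleave the silylethyl ester and return the route at diacid 17.

**Further compounds**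

F1 | step 11 | 6-ethyl-4-hydroxy-5-methyl-2H-pyran-2-one | CCc1oc(=O)cc(O)c1C
F2 | step 11 | 3-{[2,4-bis(allyloxy)-6-methoxy-5-[(2R)-2-methylbutanoyl]-3-(3-methylbut-2-enyl)phenyl]methylidene}-6-ethyl-5-methylpyran-2,4-dione | CCC1=C(C)C(=O)C(=Cc2c(OCC=C)c(CC=C(C)C)c(OCC=C)c(C(=O)[C@H](C)CC)c2OC)C(=O)O1
F3 | step 6 | 6-methoxy-2,4-bis(methoxymethoxy)-3-(3-methylbut-2-enyl)benzaldehyde | O=Cc1c(OCOC)c(CC=C(C)C)c(OCOC)cc1OC
F4 | step 6 | 2-[6-methoxy-2,4-bis(methoxymethoxy)-3-(3-methylbut-2-enyl)phenyl]-1,3-dimethylimidazolidine | CN1CCN(C)C1c1c(OCOC)c(CC=C(C)C)c(OCOC)cc1OC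
F5 | step 6 | [3-(1,3-dimethylimidazolidin-2-yl)-2-methoxy-4,6-bis(methoxymethoxy)-5-(3-methylbut-2-enyl)phenyl]lithium | CN1CCN(C)C1c1c(OCOC)c(CC=C(C)C)c(OCOC)c([Li])c1OC
F6 | step 6 | (2R)-1-[3-(1,3-dimethylimidazolidin-2-yl)-2-methoxy-4,6-bis(methoxymethoxy)-5-(3-methylbut-2-enyl)phenyl]-2-methylbutan-1-one | CN1CCN(C)C1c1c(OCOC)c(CC=C(C)C)c(OCOC)c(C(=O)[C@H](C)CC)c1OC
F7 | step 9 | 2-{[2,4-bis(allyloxy)-6-methoxy-5-[(2R)-2-methylbutanoyl]-3-(3-methylbut-2-enyl)phenyl]methyl}-3-oxo-3-[2-(trimethylsilyl)ethoxy]propanoic acid | OC(=O)C(Cc1c(OCC=C)c(CC=C(C)C)c(OCC=C)c(C(=O)[C@H](C)CC)c1OC)C(=O)OCC[Si](C)(C)C
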